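**Retrosynthetic overview**

Ring A is numbered C1 (3-hydroxy-3-methylbutyl), C2 (OMe), C3 (OMe), C4 (2-phenylethyl), C5 (H), C6 (OMe). The plan rests on the C2–C1–C6 unit, a resorcinol with the alkyl chain between its two oxygens (a 2-alkylated acetoacetate in aromatic form), flanked by the C3–C4 pair, which maps onto an ynone whose acetyl group at C3 is a masked oxygen.
Late stage: cleave O–Si, form the three O–CH3 bonds, and derive C3–O from C3–C(O)CH3 by Baeyer–Villiger oxidation.
Key disconnection: C4–C5 and C2–C3, a Diels–Alder benzannulation of bis-silyloxydiene 9 with ynone 13. Ring A is the only ring made; the phenyl ring is bought in 10.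
Diene 9 comes from methyl acetoacetate 4 and iodide 3 (from diol 1) by C-alkylation and two silylations; ynone 13 comes from 4-phenylbut-1-yne 10 by acetylation.

Key step: step 7

Remark: the target has no stereocentre, so the racemic centres of 6, 12 and 14 and the alkene geometries of 7 and 9 are of no consequence; LiN(iPr)2, nBuLi and Bu4NF are used as purchased solutions.

**Route**

Step 1
Reactants: 1 3-methylbutane-1,3-diol
Product: 2 4-iodo-2-methylbutan-2-ol
Conditions: I2, PPh3, imidazole, CH2Cl2, 0 °C to rt
Reagents that add atoms: iodine, II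
Why: Appel-type iodination should convert only the primary hydroxyl, since the tertiary hydroxyl is too hindered to be activated and displaced at this temperature.

Step 2
Reactants: 2 4-iodo-2-methylbutan-2-ol
Product: 3 triethyl[(4-iodo-2-methylbutan-2-yl)oxy]silane
Conditions: Et3SiOTf, 2,6-lutidine, CH2Cl2, −78 to 0 °C
Reagents that add atoms: triethylsilyl trifluoromethanesulfonate, CC[Si](CC)(CC)OS(=O)(=O)C(F)(F)F
Why: Silylation of a tertiary alcohol with a silyl triflate and a hindered pyridine base is standard protection chemistry, and the primary iodide is inert to it.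

Step 3
Reactants: 4 methyl acetoacetate (1.5 equiv); 3 triethyl[(4-iodo-2-methylbutan-2-yl)oxy]silane
Product: 6 methyl 2-acetyl-5-methyl-5-(triethylsilyloxy)hexanoate (racemic), via sodium enolate 5 (not isolated)
Conditions: NaH (1.4 equiv), THF, 0 °C; then 3, DMF, 50 °C
Reagents that add atoms: none
Why: Acetoacetic ester alkylation, an SN2 reaction of the stabilised enolate with an unhindered primary iodide, in which the excess of enolate limits dialkylation and the racemic centre formed is removed in step 4.

Step 4
Reactants: 6 methyl 2-acetyl-5-methyl-5-(triethylsilyloxy)hexanoate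
Product: 7 methyl 2-[3-methyl-3-(triethylsilyloxy)butyl]-3-(trimethylsilyloxy)but-2-enoate (E/Z mixture)
Conditions: Me3SiCl, Et3N, toluene, rt; filtration under argon
Reagents that add atoms: chlorotrimethylsilane, C[Si](C)(C)Cl
Why: Soft enolisation of the beta-keto ester with O-silylation of the ketone oxygen is the usual first stage in making bis-silyloxydienes, and it tolerates the 2-alkyl branch.

Step 5
Reactants: 7 methyl 2-[3-methyl-3-(triethylsilyloxy)butyl]-3-(trimethylsilyloxy)but-2-enoate
Product: 9 1-methoxy-2-[3-methyl-3-(triethylsilyloxy)butyl]-1,3-bis(trimethylsilyloxy)buta-1,3-diene, via lithium dienolate 8 (not isolated)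
Conditions: LiN(iPr)2, THF, −78 °C; then Me3SiCl, −78 °C to rt; pentane, filtration under argon
Reagents that add atoms: chlorotrimethylsilane, C[Si](C)(C)Cl
Why: Kinetic deprotonation of the gamma-methyl group gives the ester dienolate, which is silylated on oxygen (silyl ketene acetal formation); the chain CH2 on C2 cannot give an ester-conjugated anion, so only the methyl group reacts.

Step 6
Reactants: 10 4-phenylbut-1-yne
Product: 13 6-phenylhex-3-yn-2-one, via lithium acetylide 11 (not isolated), via lithium hemiaminal alkoxide 12 (not isolated)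
Conditions: nBuLi, THF, −78 °C; then MeC(O)N(OMe)Me, −78 to 0 °C; then 1 M aq. HCl, 0 °C
Reagents that add atoms: N-methoxy-N-methylacetamide, CC(=O)N(C)OC
Why: Weinreb amide acylation of a lithium acetylide, in which the chelated adduct 12 holds until the acidic quench, so the ynone never meets the acetylide and over-addition is avoided.

Step 7
Reactants: 9 1-methoxy-2-[3-methyl-3-(triethylsilyloxy)butyl]-1,3-bis(trimethylsilyloxy)buta-1,3-diene (1.5 equiv); 13 6-phenylhex-3-yn-2-one
Product: 16 1-{2,4-dihydroxy-3-[3-methyl-3-(triethylsilyloxy)butyl]-6-(2-phenylethyl)phenyl}ethanone, via cyclohexadiene ketal cycloadduct 14 (not isolated), via bis(trimethylsilyl) aryl ether 15 (not isolated)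
Conditions: toluene, 100 °C, sealed tube, argon; then THF, 0.1 M aq. HCl, 0 °C
Reagents that add atoms: none
Why: The electron-rich diene 9 and the acetyl-activated alkyne 13 should combine in a normal-electron-demand, strongly asynchronous [4+2] cycloaddition in which the unsubstituted CH2 terminus of the diene (future C5) bonds first to the beta carbon of the ynone (future C4) and the ketene acetal carbon (future C2) then bonds to the alpha carbon (future C3), so ring A is closed by an intermolecular cycloaddition whose second bond completes the six-membered ring. The closest known reaction type is the Diels–Alder benzannulation of 1-alkoxy-1,3-bis(silyloxy)buta-1,3-dienes with acetylenic ketones and esters, which delivers acyl- and alkoxycarbonyl-resorcinols. The 1,4-cyclohexadiene ketal 14 should lose methanol across C2 and C5 on heating, driven by aromatisation, and the two aryl trimethylsilyl ethers of 15 are hydrolysed by brief cold dilute acid, which the hindered tertiary triethylsilyl ether should survive. The only stereocentre formed is the ketal carbon of 14, which is racemic and vanishes on aromatisation, and the geometry of the diene does not affect the product. The step needs regioselectivity, and this is secured by the match of the largest HOMO coefficient of the diene (the CH2 terminus) with the largest LUMO coefficient of the ynone (the beta carbon bearing the phenylethyl group). Any material that aromatises by loss of silanol instead of methanol keeps a methyl ether on the C2 oxygen, which step 8 would install anyway.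

Step 8
Reactants: 16 1-{2,4-dihydroxy-3-[3-methyl-3-(triethylsilyloxy)butyl]-6-(2-phenylethyl)phenyl}ethanone
Product: 17 1-{2,4-dimethoxy-3-[3-methyl-3-(triethylsilyloxy)butyl]-6-(2-phenylethyl)phenyl}ethanone
Conditions: MeI (excess), K2CO3, DMF, 50 °C
Reagents that add atoms: iodomethane, CI
Why: Williamson ether synthesis on both phenols, with excess MeI in warm DMF to overcome the hydrogen bond between the C2 hydroxyl and the acetyl group, while K2CO3 is too weak to enolise the aryl methyl ketone.

Step 9
Reactants: 17 1-{2,4-dimethoxy-3-[3-methyl-3-(triethylsilyloxy)butyl]-6-(2-phenylethyl)phenyl}ethanone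
Product: 18 2,4-dimethoxy-3-[3-methyl-3-(triethylsilyloxy)butyl]-6-(2-phenylethyl)phenyl acetate
Conditions: mCPBA, NaHCO3, CH2Cl2, 0 °C to rt
Reagents that add atoms: 3-chloroperoxybenzoic acid, OOC(=O)c1cccc(Cl)c1
Why: Baeyer–Villiger oxidation in which the electron-rich aryl group, twisted out of conjugation by its two ortho substituents, migrates in preference to methyl and so places oxygen on C3, while the buffer protects the silyl ether.

Step 10
Reactants: 18 2,4-dimethoxy-3-[3-methyl-3-(triethylsilyloxy)butyl]-6-(2-phenylethyl)phenyl acetate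
Product: 19 2,4-dimethoxy-3-[3-methyl-3-(triethylsilyloxy)butyl]-6-(2-phenylethyl)phenol
Conditions: K2CO3 (0.2 equiv), degassed MeOH, rt, argon
Reagents that add atoms: none
Why: Base-catalysed methanolysis (transesterification) of the aryl acetate, the most labile group present, run without air because the phenol formed is electron-rich.

Step 11
Reactants: 19 2,4-dimethoxy-3-[3-methyl-3-(triethylsilyloxy)butyl]-6-(2-phenylethyl)phenol
Product: 20 triethyl({2-methyl-4-[2,3,6-trimethoxy-4-(2-phenylethyl)phenyl]butan-2-yl}oxy)silane
Conditions: MeI, K2CO3, acetone, reflux, argon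
Reagents that add atoms: iodomethane, CI
Why: Williamson methylation of a phenol that is no longer hydrogen-bonded to a carbonyl group and should therefore react readily.

Step 12
Reactants: 20 triethyl({2-methyl-4-[2,3,6-trimethoxy-4-(2-phenylethyl)phenyl]butan-2-yl}oxy)silane
Product: 21 2-methyl-4-[2,3,6-trimethoxy-4-(2-phenylethyl)phenyl]butan-2-ol
Conditions: Bu4NF, THF, rt
Reagents that add atoms: none
Why: Fluoride-mediated desilylation, driven by the Si–F bond, frees the tertiary alcohol without the acid that could ionise or dehydrate it.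

**Compound list**

1 | 3-methylbutane-1,3-diol | CC(C)(O)CCO | starting material
2 | 4-iodo-2-methylbutan-2-ol | CC(C)(O)CCI | intermediate
3 | triethyl[(4-iodo-2-methylbutan-2-yl)oxy]silane | CC[Si](CC)(CC)OC(C)(C)CCI | intermediate
4 | methyl acetoacetate | CC(=O)CC(=O)OC | starting material
5 | sodium (Z)-4-methoxy-4-oxobut-2-en-2-olate (sodium enolate of 4) | COC(=O)/C=C(/C)[O-].[Na+] | intermediate
6 | methyl 2-acetyl-5-methyl-5-(triethylsilyloxy)hexanoate (racemic) | COC(=O)C(CCC(C)(C)O[Si](CC)(CC)CC)C(C)=O | intermediate
7 | methyl 2-[3-methyl-3-(triethylsilyloxy)butyl]-3-(trimethylsilyloxy)but-2-enoate (E/Z mixture) | COC(=O)C(CCC(C)(C)O[Si](CC)(CC)CC)=C(C)O[Si](C)(C)C | intermediate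
8 | lithium 1-methoxy-2-[3-methyl-3-(triethylsilyloxy)butyl]-3-(trimethylsilyloxy)buta-1,3-dien-1-olate | [Li+].[O-]C(OC)=C(CCC(C)(C)O[Si](CC)(CC)CC)C(=C)O[Si](C)(C)C | intermediate
9 | 1-methoxy-2-[3-methyl-3-(triethylsilyloxy)butyl]-1,3-bis(trimethylsilyloxy)buta-1,3-diene (geometry not defined) | C=C(O[Si](C)(C)C)C(CCC(C)(C)O[Si](CC)(CC)CC)=C(OC)O[Si](C)(C)C | intermediate
10 | 4-phenylbut-1-yne | C#CCCc1ccccc1 | starting material
11 | (4-phenylbut-1-yn-1-yl)lithium | [Li]C#CCCc1ccccc1 | intermediate
12 | lithium 2-[methoxy(methyl)amino]-6-phenylhex-3-yn-2-olate (racemic) | [Li+].[O-]C(C)(N(C)OC)C#CCCc1ccccc1 | intermediate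
13 | 6-phenylhex-3-yn-2-one | CC(=O)C#CCCc1ccccc1 | intermediate
14 | 1-{6-methoxy-5-[3-methyl-3-(triethylsilyloxy)butyl]-2-(2-phenylethyl)-4,6-bis(trimethylsilyloxy)cyclohexa-1,4-dien-1-yl}ethanone (racemic) | CC(=O)C1=C(CCc2ccccc2)CC(O[Si](C)(C)C)=C(CCC(C)(C)O[Si](CC)(CC)CC)C1(OC)O[Si](C)(C)C | intermediate
15 | 1-{3-[3-methyl-3-(triethylsilyloxy)butyl]-6-(2-phenylethyl)-2,4-bis(trimethylsilyloxy)phenyl}ethanone | CC(=O)c1c(O[Si](C)(C)C)c(CCC(C)(C)O[Si](CC)(CC)CC)c(O[Si](C)(C)C)cc1CCc1ccccc1 | intermediate
16 | 1-{2,4-dihydroxy-3-[3-methyl-3-(triethylsilyloxy)butyl]-6-(2-phenylethyl)phenyl}ethanone | CC(=O)c1c(O)c(CCC(C)(C)O[Si](CC)(CC)CC)c(O)cc1CCc1ccccc1 | intermediate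
17 | 1-{2,4-dimethoxy-3-[3-methyl-3-(triethylsilyloxy)butyl]-6-(2-phenylethyl)phenyl}ethanone | CC(=O)c1c(OC)c(CCC(C)(C)O[Si](CC)(CC)CC)c(OC)cc1CCc1ccccc1 | intermediate
18 | 2,4-dimethoxy-3-[3-methyl-3-(triethylsilyloxy)butyl]-6-(2-phenylethyl)phenyl acetate | CC(=O)Oc1c(OC)c(CCC(C)(C)O[Si](CC)(CC)CC)c(OC)cc1CCc1ccccc1 | intermediate
19 | 2,4-dimethoxy-3-[3-methyl-3-(triethylsilyloxy)butyl]-6-(2-phenylethyl)phenol | Oc1c(OC)c(CCC(C)(C)O[Si](CC)(CC)CC)c(OC)cc1CCc1ccccc1 | intermediate
20 | triethyl({2-methyl-4-[2,3,6-trimethoxy-4-(2-phenylethyl)phenyl]butan-2-yl}oxy)silane | COc1c(OC)c(CCC(C)(C)O[Si](CC)(CC)CC)c(OC)cc1CCc1ccccc1 | intermediate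
21 | 2-methyl-4-[2,3,6-trimethoxy-4-(2-phenylethyl)phenyl]butan-2-ol | COc1cc(CCc2ccccc2)c(OC)c(OC)c1CCC(C)(C)O | target

**Step count and risks**

Total step count: 12. Longest linear sequence: 11 steps (steps 1 to 5 and 7 to 12, from 3-methylbutane-1,3-diol); the ynone arm is one step.

Steps most likely to fail:

1. Step 7. The cycloaddition of a disubstituted alkyne with a trisubstituted diene may be slower than thermal decomposition or protodesilylation of the diene, so that little cycloadduct forms. The fallback sets out from 9 and 13 and replaces the pericyclic step by a two-stage ionic annulation. A Mukaiyama–Michael addition (Me3SiOTf catalyst, CH2Cl2, −78 °C, aqueous work-up) should join the CH2 terminus of 9 to the beta carbon of 13 and give the open-chain enone keto ester methyl 2-[3-methyl-3-(triethylsilyloxy)butyl]-3,7-dioxo-5-(2-phenylethyl)oct-5-enoate F1. NaOMe in MeOH at reflux should then bring about a Claisen (Dieckmann-type) closure of the dienolate carbon next to the acetyl group onto the ester, and loss of methanol and tautomerisation should give the aromatic ketone. The route is rejoined at 16.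

2. Step 9. Peracid addition to the hindered, twisted carbonyl group may be slow, and oxidation of the electron-rich ring at C5 may compete. The fallback sets out from 17 and uses a benzylic hydroperoxide rearrangement in place of the Baeyer–Villiger oxidation. Reduction with LiAlH4 (THF, 0 °C) should give the benzylic alcohol 1-{2,4-dimethoxy-3-[3-methyl-3-(triethylsilyloxy)butyl]-6-(2-phenylethyl)phenyl}ethanol F2. Aqueous H2O2 with TsOH in THF should ionise it to the stabilised benzylic cation, whose hydroperoxide rearranges with aryl migration and releases acetaldehyde. The acid also removes the triethylsilyl group, which is harmless here because no free hydroxyl stands ortho to the chain, so the product should be 3-(3-hydroxy-3-methylbutyl)-2,4-dimethoxy-6-(2-phenylethyl)phenol F3. Methylation of the phenol alone (MeI, K2CO3, acetone) leaves the tertiary alcohol untouched, and the route is rejoined at the target 21.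

3. Step 8. O-Methylation of the C2 hydroxyl, which is hydrogen-bonded to the acetyl group and flanked on both sides, may stop short, or C-methylation at the activated C5 position may intrude. The fallback sets out from 16 and removes the acetyl group before any methylation. Dakin oxidation (H2O2, NaOH, H2O/THF, 0 °C, argon) uses the free ortho and para hydroxyls to drive aryl migration and, after hydrolysis of the acetate in the same flask, should give 3-[3-methyl-3-(triethylsilyloxy)butyl]-6-(2-phenylethyl)benzene-1,2,4-triol F4. This air-sensitive triol is methylated at once on all three oxygens (MeI, K2CO3, acetone, argon), none of which is hydrogen-bonded any longer. The route is rejoined at 20.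

**Further compounds**

F1 | step 7 | methyl 2-[3-methyl-3-(triethylsilyloxy)butyl]-3,7-dioxo-5-(2-phenylethyl)oct-5-enoate (racemic, E/Z mixture) | COC(=O)C(CCC(C)(C)O[Si](CC)(CC)CC)C(=O)CC(CCc1ccccc1)=CC(C)=O
F2 | step 9 | 1-{2,4-dimethoxy-3-[3-methyl-3-(triethylsilyloxy)butyl]-6-(2-phenylethyl)phenyl}ethanol (racemic) | CC(O)c1c(OC)c(CCC(C)(C)O[Si](CC)(CC)CC)c(OC)cc1CCc1ccccc1
F3 | step 9 | 3-(3-hydroxy-3-methylbutyl)-2,4-dimethoxy-6-(2-phenylethyl)phenol | Oc1c(OC)c(CCC(C)(C)O)c(OC)cc1CCc1ccccc1
F4 | step 8 | 3-[3-methyl-3-(triethylsilyloxy)butyl]-6-(2-phenylethyl)benzene-1,2,4-triol | Oc1c(O)c(CCC(C)(C)O[Si](CC)(CC)CC)c(O)cc1CCc1ccccc1
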